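The 5,7-dimethoxyflavone target has a ring A that bears oxygen on C5, C7 and C8a and the C4 carbonyl on C4a. That pattern is an acylphloroglucinol, the aromatic form of a folded poly-β-keto chain. The route therefore disconnects the C4a–C8a bond of ring A (equivalent to C4a–C5). A magnesium-mediated intramolecular Claisen condensation of an open-chain methyl 3,5,7-trioxonon-8-enoate, already carrying the complete 2,3,4,5-tetramethoxyphenyl ring B at C9, closes and aromatises the carbocycle in one operation. It gives the 2',4',6'-trihydroxychalcone with all fifteen skeletal carbons. Partial O-methylation and iodine/DMSO closure of ring C complete the synthesis.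

Key step: step 5

Remark: the target has no stereocentre and is achiral, so no enantiocontrol is required; the only stereo-element on the way is the E double bond of 5, 9, 10 and 11, which is set in step 2 and disappears in step 7.

Step 1
Reactants: 1 1,2,3,4-tetramethoxybenzene
Product: 3 2,3,4,5-tetramethoxybenzaldehyde, via aryl iminium chloride 2 (not isolated)
Conditions: POCl3 (1.5 equiv), DMF, 0 → 75 °C; then ice–H2O
Reagents that add atoms: N,N-dimethylformamide, CN(C)C=O (formyl carbon); water, O (carbonyl oxygen, on hydrolysis of 2)
Why: Vilsmeier–Haack formylation, in which the two unsubstituted positions of 1 are equivalent and each lies ortho to one methoxy group and para to another, so that the chloroiminium electrophile can give only one regioisomer and hydrolysis of 2 releases the aldehyde.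

Step 2
Reactants: 3 2,3,4,5-tetramethoxybenzaldehyde; 4 trimethyl phosphonoacetate
Product: 5 methyl (E)-3-(2,3,4,5-tetramethoxyphenyl)prop-2-enoate
Conditions: NaH, THF, 0 °C → rt
Reagents that add atoms: none
Why: Horner–Wadsworth–Emmons olefination of an aromatic aldehyde with a stabilised phosphonate anion, which should give the E-cinnamate through the reversible, thermodynamically controlled addition step; no stereocentre is created.

Step 3
Reactants: 6 4-hydroxy-6-methyl-2H-pyran-2-one (triacetic acid lactone)
Product: 7 methyl 3,5-dioxohexanoate
Conditions: Mg(OMe)2 (commercial solution, 1.1 equiv), MeOH, reflux; then cold 1 M HCl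
Reagents that add atoms: methanol, CO (delivered as magnesium methoxide, CO[Mg]OC)
Why: Ring-opening methanolysis (acyl substitution at the lactone carbonyl) of the enol lactone, a known conversion of triacetic acid lactone that is driven by the stable magnesium chelate of the β,δ-diketo ester, from which cold acid releases 7.

Step 4
Reactants: 7 methyl 3,5-dioxohexanoate (2 equiv); 5 methyl (E)-3-(2,3,4,5-tetramethoxyphenyl)prop-2-enoate (1 equiv)
Product: 9 methyl (E)-3,5,7-trioxo-9-(2,3,4,5-tetramethoxyphenyl)non-8-enoate, via trilithio trianion 8 (not isolated)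
Conditions: LDA (commercial solution, 3.0 equiv per 7), THF, −78 → 0 °C; then 5, −78 → 0 °C; cold dilute HCl to pH 4–5, crude 9 used at once
Reagents that add atoms: none
Why: Claisen-type C-acylation of a 1,3,5-tricarbonyl polyanion with an ester, in which the terminal carbanion of 8 (formed last, hence the most basic and nucleophilic site) attacks the ester carbonyl of 5 in the 1,2 sense, while the second equivalent of 8 removes a proton from the new, more acidic C6 methylene so that 9 rests as an unreactive polyenolate until the cold quench.

Step 5
Reactants: 9 methyl (E)-3,5,7-trioxo-9-(2,3,4,5-tetramethoxyphenyl)non-8-enoate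
Product: 10 (E)-3-(2,3,4,5-tetramethoxyphenyl)-1-(2,4,6-trihydroxyphenyl)prop-2-en-1-one
Conditions: Mg(OMe)2 (commercial solution, 5 equiv), MeOH, rt → 40 °C, Ar; then cold 1 M HCl, rapid extraction
Reagents that add atoms: none
Why: Magnesium methoxide turns 9 into a chelated polyenolate in which C6, flanked by the C5 and C7 carbonyls, adds to the ester carbonyl C1; loss of methoxide gives a 2-acylcyclohexane-1,3,5-trione that tautomerises irreversibly to the phloroglucinol, which creates the later C4a–C8a bond of the flavone (C4a–C5 is the same bond by symmetry). The closest known reaction type is the base-mediated biomimetic Claisen (Dieckmann-type) cyclisation of 3,5,7-triketo esters to acylphloroglucinols, the laboratory counterpart of the chalcone synthase folding. The one ring closure is 6-exo-trig, the ester C=O being exocyclic to the forming carbocycle. No stereocentre is formed and the E-alkene is a spectator. The step needs chemoselectivity for the Claisen mode over the C2-to-C7 aldol mode (a styryl resorcylate) and over lactonisation through the C5 enol oxygen (a 4-hydroxy-2-pyrone); excess Mg(OMe)2 keeps the three ketones enolised and chelated, so that the ester is the only acyl carbon left as an electrophile, and the C7 carbonyl is further deactivated by conjugation with the electron-rich tetramethoxystyryl group. Any pyrone that forms should be reopened by magnesium methoxide in methanol, as in step 3, whereas aromatisation makes the Claisen product a sink.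

Step 6
Reactants: 10 (E)-3-(2,3,4,5-tetramethoxyphenyl)-1-(2,4,6-trihydroxyphenyl)prop-2-en-1-one
Product: 11 (E)-1-(2-hydroxy-4,6-dimethoxyphenyl)-3-(2,3,4,5-tetramethoxyphenyl)prop-2-en-1-one
Conditions: Me2SO4 (2.2 equiv), K2CO3 (3 equiv), acetone, reflux
Reagents that add atoms: dimethyl sulfate, COS(=O)(=O)OC
Why: Williamson O-methylation under carbonate conditions, in which the para hydroxyl and one of the two equivalent ortho hydroxyls are alkylated while the remaining ortho hydroxyl is held in a hydrogen bond to the ketone and is far less nucleophilic, the same discrimination that serves in the partial methylation of phloroacetophenone.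

Step 7
Reactants: 11 (E)-1-(2-hydroxy-4,6-dimethoxyphenyl)-3-(2,3,4,5-tetramethoxyphenyl)prop-2-en-1-one
Product: 13 5,7-dimethoxy-2-(2,3,4,5-tetramethoxyphenyl)-4H-chromen-4-one, via dimethoxyflavanone 12 (not isolated)
Conditions: I2 (10 mol %), DMSO, 120 °C
Reagents that add atoms: none
Why: Iodine-catalysed oxidative cyclisation of a 2'-hydroxychalcone in DMSO, in which oxa-Michael addition of the phenol to the enone gives racemic flavanone 12, iodine dehydrogenates its C2–C3 bond (erasing the transient stereocentre) and DMSO re-oxidises the hydrogen iodide, so that iodine is needed only in catalytic amount.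

Compound list
1 | 1,2,3,4-tetramethoxybenzene | COc1ccc(OC)c(OC)c1OC | starting material
2 | N,N-dimethyl-(2,3,4,5-tetramethoxyphenyl)methaniminium chloride (formed in the flask, not isolated) | C[N+](C)=Cc1cc(OC)c(OC)c(OC)c1OC.[Cl-] | intermediate
3 | 2,3,4,5-tetramethoxybenzaldehyde | O=Cc1cc(OC)c(OC)c(OC)c1OC | intermediate
4 | trimethyl phosphonoacetate | COC(=O)CP(=O)(OC)OC | starting material
5 | methyl (E)-3-(2,3,4,5-tetramethoxyphenyl)prop-2-enoate | COC(=O)/C=C/c1cc(OC)c(OC)c(OC)c1OC | intermediate
6 | 4-hydroxy-6-methyl-2H-pyran-2-one (triacetic acid lactone) | Cc1cc(O)cc(=O)o1 | starting material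
7 | methyl 3,5-dioxohexanoate | COC(=O)CC(=O)CC(C)=O | intermediate
8 | trilithium tris-enolate (trianion) of methyl 3,5-dioxohexanoate (formed in the flask, not isolated) | [Li+].[Li+].[Li+].C=C([O-])C=C([O-])C=C([O-])OC | intermediate
9 | methyl (E)-3,5,7-trioxo-9-(2,3,4,5-tetramethoxyphenyl)non-8-enoate | COC(=O)CC(=O)CC(=O)CC(=O)/C=C/c1cc(OC)c(OC)c(OC)c1OC | intermediate
10 | (E)-3-(2,3,4,5-tetramethoxyphenyl)-1-(2,4,6-trihydroxyphenyl)prop-2-en-1-one | O=C(/C=C/c1cc(OC)c(OC)c(OC)c1OC)c1c(O)cc(O)cc1O | intermediate
11 | (E)-1-(2-hydroxy-4,6-dimethoxyphenyl)-3-(2,3,4,5-tetramethoxyphenyl)prop-2-en-1-one | COc1cc(O)c(C(=O)/C=C/c2cc(OC)c(OC)c(OC)c2OC)c(OC)c1 | intermediate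
12 | 5,7-dimethoxy-2-(2,3,4,5-tetramethoxyphenyl)chroman-4-one (racemic, formed in the flask, not isolated) | COc1cc(OC)c2C(=O)CC(c3cc(OC)c(OC)c(OC)c3OC)Oc2c1 | intermediate
13 | 5,7-dimethoxy-2-(2,3,4,5-tetramethoxyphenyl)-4H-chromen-4-one (achiral) | COc1cc(OC)c2c(=O)cc(-c3cc(OC)c(OC)c(OC)c3OC)oc2c1 | target

Total step count: 7
Longest linear sequence: 6 steps (steps 1, 2, 4, 5, 6, 7); step 3 is a one-step side branch.

Steps most likely to fail

Step 5. The chain may fold in the aldol sense (C2 onto the C7 carbonyl) or lactonise through the C5 enol oxygen instead of closing in the Claisen sense. The trihydroxychalcone may also partly ring-close on acidic work-up, which is tolerated because the carbonate conditions of step 6 reopen it. Fallback: ring A is bought instead of built. The fallback sets out from aldehyde 3, which is condensed with commercial 1-(2-hydroxy-4,6-dimethoxyphenyl)ethanone in a Claisen–Schmidt reaction (KOH, EtOH/H2O, rt). This should give chalcone 11 directly, where the route is rejoined before step 7.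

Step 4. Conjugate addition of the polyanion to the cinnamate, proton transfer from the product to unreacted trianion, or premature cyclisation of the polyenolate of 9 in the flask may erode the acylation. Fallback: the fallback sets out from 3 and comes back at 9, with the ester end masked and a non-enolisable, chelating acyl donor.
- Horner–Wadsworth–Emmons reaction of 3 with diethyl (N-methoxy-N-methylcarbamoylmethyl)phosphonate (NaH, THF) should give the Weinreb amide (E)-N-methoxy-N-methyl-3-(2,3,4,5-tetramethoxyphenyl)prop-2-enamide F1.
- Commercial 2,2,6-trimethyl-4H-1,3-dioxin-4-one is C-acetylated through its lithium dienolate (LiHMDS, THF, −78 °C; acetyl chloride) to the keto-dioxinone 2,2-dimethyl-6-(2-oxopropyl)-4H-1,3-dioxin-4-one F2.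
- The dianion of F2 (LDA, 2.2 equiv, THF, −78 °C) is acylated at its terminal carbon by F1, whose chelated tetrahedral adduct survives until the quench. This should give the diketo-dioxinone (E)-6-[2,4-dioxo-6-(2,3,4,5-tetramethoxyphenyl)hex-5-en-1-yl]-2,2-dimethyl-4H-1,3-dioxin-4-one F3.
- Thermolysis of F3 in toluene with methanol at 110 °C (retro-[4+2] to the acylketene, trapped by methanol) returns to triketo ester 9.

Step 6. The discrimination between the hydrogen-bonded and the free hydroxyls may be lost (methylation of the chelated 2'-OH, which would block ring C closure), or the phloroglucinol ring may be C-methylated. Fallback: methylation is postponed until ring C is closed. The fallback sets out from 10, which is cyclised and dehydrogenated with I2 (cat.) in DMSO at 120 °C to 5,7-dihydroxy-2-(2,3,4,5-tetramethoxyphenyl)-4H-chromen-4-one F4. Exhaustive O-methylation (excess Me2SO4, K2CO3, acetone, prolonged reflux) then needs no selectivity and comes back to the route at 13.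

Further compounds
F0 | step 5 | none | none
F1 | step 4 | (E)-N-methoxy-N-methyl-3-(2,3,4,5-tetramethoxyphenyl)prop-2-enamide | CON(C)C(=O)/C=C/c1cc(OC)c(OC)c(OC)c1OC
F2 | step 4 | 2,2-dimethyl-6-(2-oxopropyl)-4H-1,3-dioxin-4-one | CC(=O)CC1=CC(=O)OC(C)(C)O1
F3 | step 4 | (E)-6-[2,4-dioxo-6-(2,3,4,5-tetramethoxyphenyl)hex-5-en-1-yl]-2,2-dimethyl-4H-1,3-dioxin-4-one | CC1(C)OC(=O)C=C(CC(=O)CC(=O)/C=C/c2cc(OC)c(OC)c(OC)c2OC)O1
F4 | step 6 | 5,7-dihydroxy-2-(2,3,4,5-tetramethoxyphenyl)-4H-chromen-4-one | O=c1cc(-c2cc(OC)c(OC)c(OC)c2OC)oc2cc(O)cc(O)c12
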